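**Assumption:** ring A is numbered as in the target acid (C1 carboxyl carbon, C2 hydroxyl, C4 ester oxygen, C6 pentyl) and ring B as its benzoyl unit (C1 carbonyl-bearing carbon, C2 hydroxyl, C3 chlorine, C4 methoxy, C6 propyl). The target has no stereocentre, so no configuration has to be set.

## The problem

The target 13 is a para-depside: the carboxyl group of ring B (3-chloro-2-hydroxy-4-methoxy-6-propylbenzoic acid) is esterified with the C4 hydroxyl of ring A (2,4-dihydroxy-6-pentylbenzoic acid), and this aryl ester is the only link between the rings. With no stereocentre, the difficulty is regiochemical and chemoselective. Ring B carries five substituents around a single C–H, and its chlorine must sit at C3 between two oxygens, a site that direct halogenation of an aromatic resorcinol does not favour. Ring A must be acylated at the C4 oxygen only, although C2 carries a second phenol. Three groups are fragile: the ring A salicylic acid (a β-resorcylic acid that loses CO2 on heating or in acid), the aryl ester (cleaved or transacylated by alkoxides, hydroxide and amines) and the aryl chloride (at risk under hydrogenolysis). The enabling feature is that ring A C1 lies ortho to the free C2 hydroxyl and para to the C4 ester oxygen. Without its carboxyl carbon, ring A is olivetol with two equivalent hydroxyls, and the carbon can be returned last by phenol-directed ortho C–H formylation and mild oxidation.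

## Retrosynthesis

**13 to 12.** No skeletal bond is cut; the ring A C1 carboxyl is taken back to a formyl group. This keeps the decarboxylation-prone acid out of every step but the last. It also avoids carrying the acid as a benzyl or tert-butyl ester, whose removal would need hydrogenolysis beside an aryl chloride or strong acid beside a β-resorcylic acid. The forward step must oxidise an aldehyde on an electron-rich phenol without chlorinating either ring, which a buffered chlorite oxidation with an alkene scavenger should do.

**12 to 10 (key disconnection).** The ring A C1–CHO bond is cut. Cutting the ester first would lead to a ring A aldehyde that already bears two different hydroxyls. Cutting the C–C bond first leaves a monoester 10 of symmetrical olivetol, one carbon simpler and free of any acylation regiochemistry. The forward reaction must place carbon at C1 (between the C2 hydroxyl and the pentyl chain) and not at C3, must leave ring B alone, and must not cleave the ester. Magnesium-mediated ortho-formylation offers ortho delivery from the free phenol under amine base only.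

**10 to 8 and 9.** The acyl C–O bond of the depside is cut, giving ring B acid 8 and olivetol 9. Because the two hydroxyls of 9 are equivalent, the only selectivity question is mono- versus di-acylation, handled by an excess of 9. Acid 8 is used with its C2 hydroxyl free: that hydroxyl is hydrogen-bonded to the carboxyl and flanked by chlorine, so no protecting group is planned.

**8 to 7 to 6.** The ring B carboxyl is taken back to the aldehyde 7, and the C4 methyl ether to the free dihydroxy aldehyde 6. Keeping a carbonyl at C1 during methylation is the point: it makes the two ring B hydroxyls different (C2 chelated, C4 free and more acidic). Methylation before the carbonyl is present would be statistical.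

**6 to 4.** The ring B C1–CHO bond is cut to give 2-chlororesorcinol 4. Compound 4 is symmetrical, its C2 is blocked, and the two open ring positions are equivalent, so formylation can give only one isomer.

**4 to 2 to 1.** Aromatisation is undone to reach the dichlorodione 2, and both C–Cl bonds are cut to reach commercial dione 1. Chlorinating at the dione stage is preferred to chlorinating an aromatic ring because dione C2 is the only carbon flanked by two carbonyls. The chlorine is thereby fixed between the two future oxygens before the ring is aromatic.

## Roads not taken

**Alternative 1:** Ring A itself is cut at C1–C2 and C5–C6. A silyl ketene acetal diene A2, whose enol oxygen already carries the benzyl-protected ring B aroyl group, would undergo a thermal Diels–Alder reaction with benzyl oct-2-ynoate A3. Loss of ethanol and of the silyl group would give the phenol A1, and hydrogenolysis of both benzyl groups would give 13.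
- Merits: the polarisation of diene and ynoate fixes every ring A position, so there is no question of which carbon is functionalised. The carboxyl arrives as an ester, so no phenolic aldehyde has to be oxidised. In regiochemical certainty this road is better than the chosen one.
- Weak points: A2 combines a hydrolytically labile ketene acetal with an enol ester that is itself an acyl donor, and its preparation needs strong amide base in the presence of that enol ester. A β-alkyl ynoate is a sluggish dienophile, so heat is needed, which invites acyl or silyl migration. The end game is a double hydrogenolysis beside an aryl chloride, and ring B needs an extra protection.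
- Comparison: the chosen plan offers commercial olivetol, no protecting groups and roughly half the steps.

**Alternative 2:** The ester is cut at the aryl C4–O bond instead of the acyl C–O bond. The MOM-protected ring B acid A6 and the ring A boronic acid A5 would be joined by Cu(OTf)2, urea and air to give the fully protected depside A4. Acid would then remove the tert-butyl ester and both MOM ethers.
- Merits: the carboxylate acts as nucleophile, so the di-ortho substitution that slows acyl transfer in step 6 does not matter. The boron atom defines the site, and the protected intermediate is robust. In both respects this road is at least as good as the chosen one.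
- Weak points: A5 must be carboxylated, protected and borylated before the coupling. Electron-rich arylboronic acids are prone to protodeboronation and phenol formation under oxidative copper conditions. The final global acidolysis exposes the freshly freed β-resorcylic acid to acid.
- Comparison: the chosen plan is shorter by several steps and frees the acid under a mild buffer near room temperature.

**Alternative 3:** The ring A C2–O bond is cut. Pd(OAc)2 with O2 and benzoquinone would hydroxylate the carboxylate-directed ortho C–H of the 4-aroyloxy-2-pentylbenzoic acid A8 to give A7, and MOM removal would give 13.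
- Merits: only one ortho C–H flanks the carboxyl, so the site is unambiguous, which is better than the C1-versus-C3 question of the chosen key step. The logic of functionalising ring A last is the same.
- Weak points: the known conditions use a carboxylate base in a polar amide solvent above 100 °C. Under these the aryl ester can be transacylated and the product, a 4-acyloxysalicylic acid, can decarboxylate. The ring A starting acid is not a commodity, and a MOM group still has to be put on and taken off.
- Comparison: the chosen plan runs its key step at or below 80 °C with a well-precedented reaction type, at the cost of a selectivity that must be secured by the substrate.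

Key step: step 7

## Route

Step 1
Reactants: 1 5-propylcyclohexane-1,3-dione
Product: 2 2,2-dichloro-5-propylcyclohexane-1,3-dione
Conditions: SO2Cl2 (2.1 equiv), CH2Cl2, 0 °C to rt
Reagents that add atoms: sulfuryl chloride SO2Cl2, O=S(=O)(Cl)Cl
Why: Electrophilic α-chlorination of a cyclic 1,3-diketone through its enol; C2 is the only carbon flanked by both carbonyls, so both chlorines should enter there, as is known for cyclohexane-1,3-dione itself, and the remote 5-propyl group does not interfere.

Step 2
Reactants: 2 2,2-dichloro-5-propylcyclohexane-1,3-dione
Product: 4 2-chloro-5-propylbenzene-1,3-diol, via 2,4-dichloro-5-propylcyclohexane-1,3-dione 3 (not isolated)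
Conditions: dry HCl in DMF, 90–100 °C
Reagents that add atoms: none
Why: Acid-promoted dehydrochlorinative aromatisation, known for 2,2-dichlorocyclohexane-1,3-dione: HCl should shift one chlorine from C2 to C4 through the enol (3, a mixture of diastereomers), and loss of HCl across C4–C5 followed by enolisation gives the resorcinol with the remaining chlorine fixed at C2 between the two hydroxyls.

Step 3
Reactants: 4 2-chloro-5-propylbenzene-1,3-diol
Product: 6 3-chloro-2,4-dihydroxy-6-propylbenzaldehyde, via aryl iminium chloride 5 (not isolated)
Conditions: POCl3 (1.5 equiv), DMF, 0 °C to rt; then H2O, 50 °C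
Reagents that add atoms: N,N-dimethylformamide, CN(C)C=O (formyl carbon); water, O (formyl oxygen)
Why: Vilsmeier–Haack formylation of a resorcinol; C2 is blocked by chlorine and the open positions C4 and C6 are equivalent by symmetry (each ortho to one hydroxyl and para to the other), so only one aldehyde can result after hydrolysis of iminium salt 5.

Step 4
Reactants: 6 3-chloro-2,4-dihydroxy-6-propylbenzaldehyde
Product: 7 3-chloro-2-hydroxy-4-methoxy-6-propylbenzaldehyde
Conditions: MeI (1.1 equiv), K2CO3 (1.0 equiv), acetone, rt to 40 °C
Reagents that add atoms: iodomethane, CI
Why: Chemoselective Williamson O-methylation; the C4 hydroxyl is para to the formyl group, more acidic and free, while the C2 hydroxyl is held in a hydrogen bond to the aldehyde, so one equivalent of weak base should methylate C4–OH only, as is routine for 2,4-dihydroxybenzaldehydes.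

Step 5
Reactants: 7 3-chloro-2-hydroxy-4-methoxy-6-propylbenzaldehyde
Product: 8 3-chloro-2-hydroxy-4-methoxy-6-propylbenzoic acid
Conditions: NaClO2, NaH2PO4, 2-methylbut-2-ene (excess), t-BuOH/H2O, rt
Reagents that add atoms: NaClO2 (sodium chlorite), [Na+].[O-]Cl=O
Why: Pinnick oxidation of an ortho-hydroxybenzaldehyde; buffered chlorite oxidises the formyl group without touching the aryl chloride, and 2-methylbut-2-ene removes the hypochlorous acid that could otherwise chlorinate ring B C5.

Step 6
Reactants: 8 3-chloro-2-hydroxy-4-methoxy-6-propylbenzoic acid; 9 5-pentylbenzene-1,3-diol (olivetol, 3 equiv)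
Product: 10 3-hydroxy-5-pentylphenyl 3-chloro-2-hydroxy-4-methoxy-6-propylbenzoate
Conditions: DCC (1.1 equiv), DMAP (0.1 equiv), CH2Cl2, 0 °C to rt; 8 and DCC added slowly to 9
Reagents that add atoms: none
Why: Steglich esterification (carbodiimide activation with DMAP as acyl-transfer catalyst); the two hydroxyls of 9 are equivalent, so only mono- versus di-acylation has to be managed, which the recoverable excess of 9 does statistically, and the ring B hydroxyl of 8 is hydrogen-bonded to its carboxyl and flanked by chlorine, so it should not compete as a nucleophile.

Step 7
Reactants: 10 3-hydroxy-5-pentylphenyl 3-chloro-2-hydroxy-4-methoxy-6-propylbenzoate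
Product: 12 4-formyl-3-hydroxy-5-pentylphenyl 3-chloro-2-hydroxy-4-methoxy-6-propylbenzoate, via ring A salicyl alcohol 11 (not isolated)
Conditions: MgCl2 (anhydrous, 3 equiv), Et3N (6 equiv), (CH2O)n (7 equiv), MeCN, reflux; then cold 1 M HCl
Reagents that add atoms: paraformaldehyde (reacts as formaldehyde), C=O
Why: MgCl2 and Et3N convert both phenols of 10 into magnesium phenoxides, and the ring A phenoxide binds monomeric formaldehyde at magnesium and delivers it through a six-membered transition state to an ortho carbon. Rearomatisation gives the magnesium salt of salicyl alcohol 11, which passes a hydride to a second formaldehyde (Oppenauer-type transfer) to give the aldehyde and methanol. The closest known reaction is the Casnati–Skattebøl ortho-formylation of phenols, which is established for 3,5-disubstituted phenols including resorcinol monoethers bearing a 5-alkyl group. No ring closes and no stereocentre forms. Ring selectivity: ring B cannot react because both carbons ortho to its hydroxyl (C1 and C3) are substituted and magnesium-bound delivery does not reach the para position C5. Site selectivity on ring A: C1 is para to the C4 ester oxygen and flanked by an alkyl group, whereas C3 lies between two oxygen substituents, is inductively deactivated by the adjacent acyloxy group and is shielded by the di-ortho-substituted aroyl residue, so C1 should be preferred, in line with the general formylation of 5-alkylresorcinol derivatives next to the alkyl chain. Chemoselectivity: only an amine base and magnesium phenoxides are present, and the depside carbonyl is flanked by the propyl group and the magnesiated ring B C2 oxygen, so ester cleavage should be slow.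

Step 8
Reactants: 12 4-formyl-3-hydroxy-5-pentylphenyl 3-chloro-2-hydroxy-4-methoxy-6-propylbenzoate
Product: 13 4-[(3-chloro-2-hydroxy-4-methoxy-6-propylbenzoyl)oxy]-2-hydroxy-6-pentylbenzoic acid
Conditions: NaClO2 (3 equiv), NaH2PO4 (3 equiv), 2-methylbut-2-ene (20 equiv), t-BuOH/THF/H2O, 0 °C to rt
Reagents that add atoms: NaClO2 (sodium chlorite), [Na+].[O-]Cl=O
Why: Pinnick oxidation, known for ortho-hydroxybenzaldehydes; the mildly acidic buffer and low temperature should spare the aryl ester and the decarboxylation-prone product, and the large excess of alkene scavenger protects ring A C3 and C5 from hypochlorous acid.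

## Compound list

1 | 5-propylcyclohexane-1,3-dione | CCCC1CC(=O)CC(=O)C1 | starting material
2 | 2,2-dichloro-5-propylcyclohexane-1,3-dione | CCCC1CC(=O)C(Cl)(Cl)C(=O)C1 | intermediate
3 | 2,4-dichloro-5-propylcyclohexane-1,3-dione (mixture of diastereomers, formed in the flask, not isolated) | CCCC1CC(=O)C(Cl)C(=O)C1Cl | intermediate
4 | 2-chloro-5-propylbenzene-1,3-diol | CCCc1cc(O)c(Cl)c(O)c1 | intermediate
5 | N-[(3-chloro-2,4-dihydroxy-6-propylphenyl)methylidene]-N-methylmethanaminium chloride (formed in the flask, not isolated) | CCCc1cc(O)c(Cl)c(O)c1C=[N+](C)C.[Cl-] | intermediate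
6 | 3-chloro-2,4-dihydroxy-6-propylbenzaldehyde | CCCc1cc(O)c(Cl)c(O)c1C=O | intermediate
7 | 3-chloro-2-hydroxy-4-methoxy-6-propylbenzaldehyde | CCCc1cc(OC)c(Cl)c(O)c1C=O | intermediate
8 | 3-chloro-2-hydroxy-4-methoxy-6-propylbenzoic acid | CCCc1cc(OC)c(Cl)c(O)c1C(=O)O | intermediate
9 | 5-pentylbenzene-1,3-diol (olivetol) | CCCCCc1cc(O)cc(O)c1 | starting material
10 | 3-hydroxy-5-pentylphenyl 3-chloro-2-hydroxy-4-methoxy-6-propylbenzoate | CCCCCc1cc(O)cc(OC(=O)c2c(CCC)cc(OC)c(Cl)c2O)c1 | intermediate
11 | 3-hydroxy-4-(hydroxymethyl)-5-pentylphenyl 3-chloro-2-hydroxy-4-methoxy-6-propylbenzoate (present as its magnesium salt, not isolated) | CCCCCc1cc(OC(=O)c2c(CCC)cc(OC)c(Cl)c2O)cc(O)c1CO | intermediate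
12 | 4-formyl-3-hydroxy-5-pentylphenyl 3-chloro-2-hydroxy-4-methoxy-6-propylbenzoate | CCCCCc1cc(OC(=O)c2c(CCC)cc(OC)c(Cl)c2O)cc(O)c1C=O | intermediate
13 | 4-[(3-chloro-2-hydroxy-4-methoxy-6-propylbenzoyl)oxy]-2-hydroxy-6-pentylbenzoic acid | CCCCCc1cc(OC(=O)c2c(CCC)cc(OC)c(Cl)c2O)cc(O)c1C(=O)O | target

## Step count and risk

Total step count: 8. Longest linear sequence: 8 steps (1 to 13); olivetol 9 enters at step 6.

**Step 7 (key step).** Two processes are most likely to go wrong.
- Loss of site selectivity: formaldehyde could be delivered to ring A C3 instead of C1, since both carbons are ortho to the magnesium phenoxide.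
- Acyl transfer from the aryl ester to the magnesium methoxide formed in the redox step, or to a second ring A phenoxide.

Fallback: it sets out from 9 and 8 and comes back at 12, moving the formylation ahead of the esterification. Olivetol 9 is formylated under Vilsmeier–Haack conditions (POCl3, DMF), passing through the iminium salt N-[(2,4-dihydroxy-6-pentylphenyl)methylidene]-N-methylmethanaminium chloride F1. Aqueous hydrolysis gives 2,4-dihydroxy-6-pentylbenzaldehyde F2, the established regiochemical outcome for 5-alkylresorcinols. DCC/DMAP coupling of 8 then acylates the non-chelated 4-hydroxyl of F2 to give 12.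

**Step 8.** Most likely failures are electrophilic chlorination of ring A by hypochlorous acid or chlorine dioxide outrunning the scavenger, slow oxidation of the hydrogen-bonded aldehyde, and decarboxylation of the product during acidic work-up.

Fallback: it sets out from 12 and comes back at 13. Both phenols are acetylated (Ac2O, pyridine, DMAP) to give 3-(acetyloxy)-4-formyl-5-pentylphenyl 2-(acetyloxy)-3-chloro-4-methoxy-6-propylbenzoate F3. The now electron-poorer, phenol-free aldehyde is oxidised with NaClO2/NaH2PO4/2-methylbut-2-ene to 2-(acetyloxy)-4-{[2-(acetyloxy)-3-chloro-4-methoxy-6-propylbenzoyl]oxy}-6-pentylbenzoic acid F4. The two acetates, whose carbonyls are unhindered, are then removed with NH4OAc in aqueous methanol at rt in preference to the di-ortho-substituted depside ester, giving 13.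

**Step 6.** Most likely failures are over-acylation to the diester, rearrangement of the hindered O-acylisourea to an N-acylurea before the phenol attacks, and self-esterification of 8.

Fallback: it sets out from 9 and comes back at 10, desymmetrising olivetol before the coupling. Compound 9 is monosilylated (TBSCl, 1 equiv, imidazole, DMF; diol and bis-ether separated) to 3-{[tert-butyl(dimethyl)silyl]oxy}-5-pentylphenol F5. With only one free hydroxyl, F5 can be coupled with an excess of 8 under DCC/DMAP to give 3-{[tert-butyl(dimethyl)silyl]oxy}-5-pentylphenyl 3-chloro-2-hydroxy-4-methoxy-6-propylbenzoate F6. HF·pyridine in THF at 0 °C then frees 10.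

**Step 2.** Most likely failures are incomplete chlorine migration and elimination, transfer of positive chlorine to the product (over-chlorination), or reductive loss of chlorine, any of which would leave mixtures of resorcinols.

Fallback: it sets out from 1 and comes back at 4, placing the chlorine by directed metalation.
- Dione 1 is dehydrogenated over Pd/C in a refluxing high-boiling ether to 5-propylbenzene-1,3-diol F7.
- F7 is protected (MOMCl, i-Pr2NEt, CH2Cl2) as 1,3-bis(methoxymethoxy)-5-propylbenzene F8.
- n-BuLi in THF at 0 °C metalates the carbon between the two MOM ethers to give [2,6-bis(methoxymethoxy)-4-propylphenyl]lithium F9.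
- Hexachloroethane converts F9 into 2-chloro-1,3-bis(methoxymethoxy)-5-propylbenzene F10.
- HCl in methanol removes both MOM groups to give 4.

**Step 4.** Most likely failures are methylation of both hydroxyls or of the wrong one, since the flanking chlorine raises the acidity of both.

Fallback: it sets out from 6 and comes back at 7. Exhaustive methylation (MeI in excess, K2CO3, DMF) gives 3-chloro-2,4-dimethoxy-6-propylbenzaldehyde F11. BCl3 (1.1 equiv, CH2Cl2, −78 to 0 °C) then cleaves only the C2 methyl ether, which is chelated to the ortho formyl group, giving 7.

## Further compounds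

F1 | step 7 | N-[(2,4-dihydroxy-6-pentylphenyl)methylidene]-N-methylmethanaminium chloride | CCCCCc1cc(O)cc(O)c1C=[N+](C)C.[Cl-]
F2 | step 7 | 2,4-dihydroxy-6-pentylbenzaldehyde | CCCCCc1cc(O)cc(O)c1C=O
F3 | step 8 | 3-(acetyloxy)-4-formyl-5-pentylphenyl 2-(acetyloxy)-3-chloro-4-methoxy-6-propylbenzoate | CCCCCc1cc(OC(=O)c2c(CCC)cc(OC)c(Cl)c2OC(C)=O)cc(OC(C)=O)c1C=O
F4 | step 8 | 2-(acetyloxy)-4-{[2-(acetyloxy)-3-chloro-4-methoxy-6-propylbenzoyl]oxy}-6-pentylbenzoic acid | CCCCCc1cc(OC(=O)c2c(CCC)cc(OC)c(Cl)c2OC(C)=O)cc(OC(C)=O)c1C(=O)O
F5 | step 6 | 3-{[tert-butyl(dimethyl)silyl]oxy}-5-pentylphenol | CCCCCc1cc(O)cc(O[Si](C)(C)C(C)(C)C)c1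
F6 | step 6 | 3-{[tert-butyl(dimethyl)silyl]oxy}-5-pentylphenyl 3-chloro-2-hydroxy-4-methoxy-6-propylbenzoate | CCCCCc1cc(O[Si](C)(C)C(C)(C)C)cc(OC(=O)c2c(CCC)cc(OC)c(Cl)c2O)c1
F7 | step 2 | 5-propylbenzene-1,3-diol | CCCc1cc(O)cc(O)c1
F8 | step 2 | 1,3-bis(methoxymethoxy)-5-propylbenzene | CCCc1cc(OCOC)cc(OCOC)c1
F9 | step 2 | [2,6-bis(methoxymethoxy)-4-propylphenyl]lithium | CCCc1cc(OCOC)c([Li])c(OCOC)c1
F10 | step 2 | 2-chloro-1,3-bis(methoxymethoxy)-5-propylbenzene | CCCc1cc(OCOC)c(Cl)c(OCOC)c1
F11 | step 4 | 3-chloro-2,4-dimethoxy-6-propylbenzaldehyde | CCCc1cc(OC)c(Cl)c(OC)c1C=O
A1 | alternative 1 | benzyl 4-{[2-(benzyloxy)-3-chloro-4-methoxy-6-propylbenzoyl]oxy}-2-hydroxy-6-pentylbenzoate | CCCCCc1cc(OC(=O)c2c(CCC)cc(OC)c(Cl)c2OCc2ccccc2)cc(O)c1C(=O)OCc1ccccc1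
A2 | alternative 1 | 4-ethoxy-4-[(trimethylsilyl)oxy]buta-1,3-dien-2-yl 2-(benzyloxy)-3-chloro-4-methoxy-6-propylbenzoate | CCOC(O[Si](C)(C)C)=CC(=C)OC(=O)c1c(CCC)cc(OC)c(Cl)c1OCc1ccccc1
A3 | alternative 1 | benzyl oct-2-ynoate | CCCCCC#CC(=O)OCc1ccccc1
A4 | alternative 2 | tert-butyl 4-{[3-chloro-4-methoxy-2-(methoxymethoxy)-6-propylbenzoyl]oxy}-2-(methoxymethoxy)-6-pentylbenzoate | CCCCCc1cc(OC(=O)c2c(CCC)cc(OC)c(Cl)c2OCOC)cc(OCOC)c1C(=O)OC(C)(C)C
A5 | alternative 2 | [4-(tert-butoxycarbonyl)-3-(methoxymethoxy)-5-pentylphenyl]boronic acid | CCCCCc1cc(B(O)O)cc(OCOC)c1C(=O)OC(C)(C)C
A6 | alternative 2 | 3-chloro-4-methoxy-2-(methoxymethoxy)-6-propylbenzoic acid | CCCc1cc(OC)c(Cl)c(OCOC)c1C(=O)O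
A7 | alternative 3 | 4-{[3-chloro-4-methoxy-2-(methoxymethoxy)-6-propylbenzoyl]oxy}-2-hydroxy-6-pentylbenzoic acid | CCCCCc1cc(OC(=O)c2c(CCC)cc(OC)c(Cl)c2OCOC)cc(O)c1C(=O)O
A8 | alternative 3 | 4-{[3-chloro-4-methoxy-2-(methoxymethoxy)-6-propylbenzoyl]oxy}-2-pentylbenzoic acid | CCCCCc1cc(OC(=O)c2c(CCC)cc(OC)c(Cl)c2OCOC)ccc1C(=O)O
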